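Everything hinges on the C4–C5 bond. C4 is the α-carbon of the ring A carbonyl at C3, and quaternary C5 is the γ-carbon of the ring B carbonyl at C8 (through C7 and C6), so the two carbons are enol and dienol termini and can be joined by oxidation. A single anodic step makes C4–C5, closes ring A, sets C4 and C5 and unveils the C3 ketone together with the C6–C7–C8 enone. Its substrate is a ring B cyclohexa-1,3-diene silyl dienol ether (C8=C7, C6=C5) with trans silyloxy at C9 and a C10 chain ending in the (Z)-silyl enol ether of the C3 ketone.

Key step: step 10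

Remark: locants are eremophilane numbers (ring A: C1–C5 and C10; ring B: C5–C10; C14 on C5, C15 on C4); β denotes the face that carries C14.
Assumption: (R)-4-methylcyclohex-2-en-1-one is bought as the single enantiomer; it is also reached in three known steps from (R)-pulegone.
Precursor design: the donor enol ether at C3 carries triethylsilyl, the diene oxygen and O-9 carry tert-butyldimethylsilyl; the (Z)-geometry is used to set C4 kinetically, and the C3 ketone is reduced directly after the key step so that C4 cannot equilibrate.

Step 1
Reactants: 1 (R)-4-methylcyclohex-2-en-1-one; 2 2-(2-bromoethyl)-1,3-dioxolane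
Product: 4 {[(3S,4R)-3-[2-(1,3-dioxolan-2-yl)ethyl]-4-methylcyclohex-1-en-1-yl]oxy}trimethylsilane (C8=C9 enol ether with the C10 chain trans to the C5 methyl), via Grignard reagent 3 (not isolated)
Conditions: Mg, THF, 25 °C; then CuBr·SMe2 (10 mol%), Me3SiCl, 1, THF, −78 °C
Reagents that add atoms: chlorotrimethylsilane, C[Si](C)(C)Cl
Why: Copper-catalysed conjugate addition of the Grignard reagent with silyl trapping should deliver the acetal chain to C10 anti to the neighbouring C5 methyl, which sets C10 and fixes the enol ether at C8=C9.

Step 2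
Reactants: 4 the trimethylsilyl enol ether
Product: 7 (2R,3S,4R)-3-[2-(1,3-dioxolan-2-yl)ethyl]-2-hydroxy-4-methylcyclohexan-1-one (9β-hydroxy trans to the C10 chain), via silyloxy epoxide 5 (not isolated), via α-trimethylsilyloxy ketone 6 (not isolated)
Conditions: mCPBA, CH2Cl2, −20 to 0 °C; then citric acid (cat.), MeOH, 20 °C
Reagents that add atoms: 3-chloroperoxybenzoic acid, OOC(=O)c1cccc(Cl)c1
Why: Rubottom oxidation, in which the peracid should epoxidise the enol ether on the face opposite the adjacent C10 chain, the silyloxy epoxide opens with 1,4-silyl shift and mild methanolysis frees the C9 hydroxyl trans to the chain (both equatorial), which sets C9.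

Step 3
Reactants: 7 the α-hydroxy ketone
Product: 8 (2R,3S,4R)-2-[(tert-butyldimethylsilyl)oxy]-3-[2-(1,3-dioxolan-2-yl)ethyl]-4-methylcyclohexan-1-one
Conditions: TBSCl, imidazole, DMF, 20 °C
Reagents that add atoms: tert-butyldimethylsilyl chloride, CC(C)(C)[Si](C)(C)Cl
Why: Imidazole-promoted silylation of a secondary alcohol should protect O-9 as a robust silyl ether without touching any stereocentre.

Step 4
Reactants: 8 the silyloxy ketone
Product: 10 (4R,5S,6R)-6-[(tert-butyldimethylsilyl)oxy]-5-[2-(1,3-dioxolan-2-yl)ethyl]-4-methylcyclohex-2-en-1-one (C6=C7 enone), via lithium enolate 9 (not isolated)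
Conditions: LiN(iPr)2, THF, −78 °C; then PhS(Cl)=NtBu, −78 °C
Reagents that add atoms: none
Why: Mukaiyama dehydrogenation, in which kinetic deprotonation should take the C7 methylene because the other α-carbon is tertiary and carries the silyloxy group, and sulfinimidoyl transfer followed by syn-elimination gives the C6=C7 enone without a new stereocentre.

Step 5
Reactants: 10 the acetal enone
Product: 11 3-[(1S,2R,6R)-2-[(tert-butyldimethylsilyl)oxy]-6-methyl-3-oxocyclohex-4-en-1-yl]propanal
Conditions: PPTS, acetone/H2O (9:1), 55 °C
Reagents that add atoms: water, O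
Why: Acid-catalysed acetal hydrolysis with a weak acid should free the aldehyde while the secondary silyl ether and the enone survive, and epimerisation at C5 would be without consequence because that centre is erased in step 9.

Step 6
Reactants: 11 the aldehyde; 12 vinylmagnesium bromide
Product: 13 (4R,5S,6R)-6-[(tert-butyldimethylsilyl)oxy]-5-(3-hydroxypent-4-en-1-yl)-4-methylcyclohex-2-en-1-one (both C3 epimers)
Conditions: THF, −78 °C; then aq. NH4Cl
Reagents that add atoms: none
Why: Grignard 1,2-addition should be chemoselective for the aldehyde over the conjugated ring ketone shielded by the neighbouring silyloxy group, and the new carbinol centre, formed as a mixture, is removed in the next step.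

Step 7
Reactants: 13 the allylic alcohol
Product: 14 (4R,5S,6R)-6-[(tert-butyldimethylsilyl)oxy]-4-methyl-5-(3-oxopent-4-en-1-yl)cyclohex-2-en-1-one
Conditions: DMP, CH2Cl2, 0 °C
Reagents that add atoms: none
Why: Dess–Martin oxidation should convert the allylic alcohol into the vinyl ketone under neutral conditions that spare the ring enone and the silyl ether.

Step 8
Reactants: 14 the vinyl ketone
Product: 15 (4R,5S,6R)-6-[(tert-butyldimethylsilyl)oxy]-4-methyl-5-[(3Z)-3-[(triethylsilyl)oxy]pent-3-en-1-yl]cyclohex-2-en-1-one
Conditions: Et3SiH (1.1 equiv), RhCl(PPh3)3 (1 mol%), THF, 20 °C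
Reagents that add atoms: triethylsilane, CC[SiH](CC)CC
Why: Rhodium-catalysed 1,4-hydrosilylation of the unhindered terminal vinyl ketone, faster than that of the ring enone whose β-carbon adjoins the branched C5, passes through the s-cis oxa-allyl complex and should give the C3=C4 enol ether regiospecifically with (Z)-geometry.

Step 9
Reactants: 15 the enone bearing the (Z)-triethylsilyl enol ether
Product: 17 tert-butyl{[(5S,6R)-6-[(tert-butyldimethylsilyl)oxy]-4-methyl-5-[(3Z)-3-[(triethylsilyl)oxy]pent-3-en-1-yl]cyclohexa-1,3-dien-1-yl]oxy}dimethylsilane (the bis(silyl enol ether) precursor), via potassium dienolate 16 (not isolated)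
Conditions: KN(SiMe3)2, THF, −78 °C; then TBSOTf, −78 °C
Reagents that add atoms: tert-butyldimethylsilyl trifluoromethanesulfonate, CC(C)(C)[Si](C)(C)OS(=O)(=O)C(F)(F)F
Why: Vinylogous (γ) enolisation, in which the hindered amide base should remove H-5 because the only α′-hydrogen sits on the tertiary silyloxy-bearing C9, and O-silylation of the through-conjugated dienolate gives the C8=C7–C6=C5 dienol ether while the C3 enol ether, C9 and C10 stay intact and the C5 centre is deliberately erased.

Step 10
Reactants: 17 the bis(silyl enol ether)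
Product: 18 (1R,4aS,5R,8aS)-1-[(tert-butyldimethylsilyl)oxy]-4a,5-dimethyl-4a,5,8,8a-tetrahydronaphthalene-2,6(1H,7H)-dione (cis-fused 3,8-diketone with C6=C7 enone; 9β-silyloxy; 4β,5β-dimethyl; 10β-H)
Conditions: undivided cell, reticulated vitreous carbon anode, Pt cathode, constant current (2.2 F/mol), LiClO4 (0.1 M), 2,6-lutidine, MeOH/CH2Cl2 (1:4), 0 °C
Reagents that add atoms: none
Why: Proposed new method: The ring B dienol ether, the more easily oxidised of the two enol ethers, should lose one electron at the anode to give a radical cation with spin and charge at C5 and C7, the tethered (Z)-enol ether adds through C4 to C5, and the resulting silyloxyallyl radical is oxidised again while methanol removes both silyl groups to leave the C3 ketone and the C6=C7–C8 enone. The closest known reaction types are the anodic cyclisation of an enol ether radical cation onto a tethered silyl enol ether and the cross-coupling of silyl enol ethers with the terminus of 1-silyloxy-1,3-dienes promoted by tetravalent cerium; the intramolecular anodic version onto a fully substituted dienol terminus is the new element. Ring A closes in the 6-exo-trig mode with respect to C5=C6. C5 is controlled by the short tether, which must attack perpendicular to the diene and can reach only the face of C5 on the side of C1, so H-10 and C14 end up cis; C4 is controlled by the (Z)-enol ether in a chair transition state, which places C15 equatorial and cis to C14. The step needs attack at the γ-carbon C5 and not at the α-carbon C7, which the three-carbon tether secures because C7 would require an eight-membered ring, and it needs cyclisation to outrun proton loss from the diene radical cation (aromatisation of ring B), which the intramolecular trap and the hindered pyridine base favour.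

Step 11
Reactants: 18 the cis-fused enedione
Product: 19 3β-alcohol (18 with the C3 ketone reduced; hydroxyl β and cis to C15; C6=C7–C8 enone and 9β-silyloxy unchanged)
Conditions: LiAlH(OtBu)3, THF, −78 to −30 °C
Reagents that add atoms: none
Why: Hydride reduction with a bulky alkoxyaluminium hydride should be chemoselective for the saturated C3 ketone over the hindered conjugated C8 ketone and should come from the face away from the C14 methyl, which is 1,3-diaxial to the opposite trajectory (the 3,3,5-trimethylcyclohexanone pattern), giving the 3β-alcohol and at the same time removing the ketone that could epimerise C4.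

Step 12
Reactants: 19 the 3β-alcohol
Product: 20 7-iodo enone (19 with iodine on C7)
Conditions: I2, pyridine, CH2Cl2, 20 °C, dark
Reagents that add atoms: iodine, II
Why: α-Iodination of the enone by reversible pyridine addition at C6, iodination of the enolate at C7 and elimination (a Baylis–Hillman-type addition–elimination) is standard for 4,4-disubstituted cyclohexenones and should tolerate the free alcohol.

Step 13
Reactants: 20 the 7-iodo enone; 21 isopropenylboronic acid pinacol ester
Product: 22 7-isopropenyl dienone 3β-alcohol (20 with prop-1-en-2-yl in place of iodine)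
Conditions: Pd(dppf)Cl2 (5 mol%), K3PO4, THF/H2O, 40 °C
Reagents that add atoms: none
Why: Suzuki–Miyaura coupling of the α-iodoenone with the alkenylboronate should install the three-carbon unit at C7 under a mild phosphate base that does not enolise the silyloxy-bearing C9, and no stereocentre is formed.

Step 14
Reactants: 22 the dienone 3β-alcohol; 23 angelic acid ((Z)-2-methylbut-2-enoic acid)
Product: 24 3α-angelate (22 with the C3 oxygen inverted to the α face, trans to C15, and esterified as the (Z)-2-methylbut-2-enoate; 9β-silyloxy retained)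
Conditions: PPh3, DIAD, toluene, 0 to 20 °C
Reagents that add atoms: none
Why: Mitsunobu esterification should displace the activated 3β-oxygen with inversion by the angelate anion, giving the 3α-ester, because in the chair that relieves the hydroxyl/C14 diaxial contact the C–O bond is equatorial and has no anti-periplanar hydrogen for elimination, and because the acid reacts as its carboxylate the (Z)-geometry is not at risk.

Step 15
Reactants: 24 the 3α-angelate silyl ether
Product: 25 9β-alcohol (24 with the silyl group removed from O-9)
Conditions: HF·pyridine, THF, 0 °C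
Reagents that add atoms: none
Why: Fluoride-assisted cleavage of the secondary silyl ether under mildly acidic, non-basic conditions should preserve the angelate, the dienone and the configuration at C9.

Step 16
Reactants: 25 the 9β-alcohol; 26 3-methylbut-2-enoic acid (senecioic acid)
Product: 27 3α-angelate 9β-senecioate dienone (25 with O-9 acylated as the 3-methylbut-2-enoate)
Conditions: EDC·HCl, DMAP (cat.), CH2Cl2, 0 to 20 °C
Reagents that add atoms: none
Why: Steglich esterification should acylate the α-hydroxy ketone without strong base, so that neither C9 nor the angelate double bond isomerises.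

Step 17
Reactants: 27 the diester dienone
Product: 28 target CNP0375730.2 (3α-angeloyloxy-9β-senecioyloxy-10βH-eremophil-11-en-8-one; 4β,5β-dimethyl; 7β-isopropenyl)
Conditions: [(Ph3P)CuH]6 (0.5 equiv), H2O (5 equiv), degassed toluene, 20 °C
Reagents that add atoms: none
Why: Copper hydride conjugate reduction should be selective for the ring enone over the β-substituted angelate and senecioate, hydride adding at C6 and water protonating the copper enolate at C7 (α-protonation keeps the isopropenyl group out of conjugation) along the axial direction of the chair with O-9 equatorial, which places the isopropenyl group equatorial (β), also the more stable C7 epimer.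

Compound list
1 | (R)-4-methylcyclohex-2-en-1-one | C[C@@H]1CCC(=O)C=C1 | starting material
2 | 2-(2-bromoethyl)-1,3-dioxolane | BrCCC1OCCO1 | starting material
3 | [2-(1,3-dioxolan-2-yl)ethyl]magnesium bromide | Br[Mg]CCC1OCCO1 | intermediate
4 | {[(3S,4R)-3-[2-(1,3-dioxolan-2-yl)ethyl]-4-methylcyclohex-1-en-1-yl]oxy}trimethylsilane | C[C@@H]1CCC(O[Si](C)(C)C)=C[C@H]1CCC2OCCO2 | intermediate
5 | 8β,9β-epoxide of 4 (1-trimethylsilyloxy-7-oxabicyclo[4.1.0]heptane, epoxide oxygen anti to the C10 chain) | C[C@@H]1CC[C@]2(O[Si](C)(C)C)O[C@@H]2[C@H]1CCC3OCCO3 | intermediate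
6 | (2R,3S,4R)-3-[2-(1,3-dioxolan-2-yl)ethyl]-4-methyl-2-(trimethylsilyloxy)cyclohexan-1-one | C[C@@H]1CCC(=O)[C@H](O[Si](C)(C)C)[C@H]1CCC2OCCO2 | intermediate
7 | (2R,3S,4R)-3-[2-(1,3-dioxolan-2-yl)ethyl]-2-hydroxy-4-methylcyclohexan-1-one | C[C@@H]1CCC(=O)[C@H](O)[C@H]1CCC2OCCO2 | intermediate
8 | (2R,3S,4R)-2-[(tert-butyldimethylsilyl)oxy]-3-[2-(1,3-dioxolan-2-yl)ethyl]-4-methylcyclohexan-1-one | C[C@@H]1CCC(=O)[C@H](O[Si](C)(C)C(C)(C)C)[C@H]1CCC2OCCO2 | intermediate
9 | lithium enolate of 8 (C8=C7) | C[C@@H]1CC=C(O[Li])[C@H](O[Si](C)(C)C(C)(C)C)[C@H]1CCC2OCCO2 | intermediate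
10 | (4R,5S,6R)-6-[(tert-butyldimethylsilyl)oxy]-5-[2-(1,3-dioxolan-2-yl)ethyl]-4-methylcyclohex-2-en-1-one | C[C@@H]1C=CC(=O)[C@H](O[Si](C)(C)C(C)(C)C)[C@H]1CCC2OCCO2 | intermediate
11 | 3-[(1S,2R,6R)-2-[(tert-butyldimethylsilyl)oxy]-6-methyl-3-oxocyclohex-4-en-1-yl]propanal | C[C@@H]1C=CC(=O)[C@H](O[Si](C)(C)C(C)(C)C)[C@H]1CCC=O | intermediate
12 | vinylmagnesium bromide | C=C[Mg]Br | starting material
13 | (4R,5S,6R)-6-[(tert-butyldimethylsilyl)oxy]-5-(3-hydroxypent-4-en-1-yl)-4-methylcyclohex-2-en-1-one (C3 epimers) | C[C@@H]1C=CC(=O)[C@H](O[Si](C)(C)C(C)(C)C)[C@H]1CCC(O)C=C | intermediate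
14 | (4R,5S,6R)-6-[(tert-butyldimethylsilyl)oxy]-4-methyl-5-(3-oxopent-4-en-1-yl)cyclohex-2-en-1-one | C[C@@H]1C=CC(=O)[C@H](O[Si](C)(C)C(C)(C)C)[C@H]1CCC(=O)C=C | intermediate
15 | (4R,5S,6R)-6-[(tert-butyldimethylsilyl)oxy]-4-methyl-5-[(3Z)-3-[(triethylsilyl)oxy]pent-3-en-1-yl]cyclohex-2-en-1-one | C[C@@H]1C=CC(=O)[C@H](O[Si](C)(C)C(C)(C)C)[C@H]1CC/C(O[Si](CC)(CC)CC)=C/C | intermediate
16 | potassium dienolate of 15 (C8=C7–C6=C5) | CC1=CC=C(O[K])[C@H](O[Si](C)(C)C(C)(C)C)[C@H]1CC/C(O[Si](CC)(CC)CC)=C/C | intermediate
17 | tert-butyl{[(5S,6R)-6-[(tert-butyldimethylsilyl)oxy]-4-methyl-5-[(3Z)-3-[(triethylsilyl)oxy]pent-3-en-1-yl]cyclohexa-1,3-dien-1-yl]oxy}dimethylsilane | CC1=CC=C(O[Si](C)(C)C(C)(C)C)[C@H](O[Si](C)(C)C(C)(C)C)[C@H]1CC/C(O[Si](CC)(CC)CC)=C/C | intermediate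
18 | (1R,4aS,5R,8aS)-1-[(tert-butyldimethylsilyl)oxy]-4a,5-dimethyl-4a,5,8,8a-tetrahydronaphthalene-2,6(1H,7H)-dione | C1=C[C@@]2(C)[C@H](CCC(=O)[C@@H]2C)[C@@H](O[Si](C)(C)C(C)(C)C)C1=O | intermediate
19 | 3β-alcohol of 18 (3β-hydroxy, 9β-silyloxy, 4β,5β-dimethyl, 10β-H, 6-en-8-one) | C1=C[C@@]2(C)[C@H](CC[C@H](O)[C@@H]2C)[C@@H](O[Si](C)(C)C(C)(C)C)C1=O | intermediate
20 | 7-iodo derivative of 19 | IC1=C[C@@]2(C)[C@H](CC[C@H](O)[C@@H]2C)[C@@H](O[Si](C)(C)C(C)(C)C)C1=O | intermediate
21 | isopropenylboronic acid pinacol ester | CC(=C)B1OC(C)(C)C(C)(C)O1 | starting material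
22 | 7-isopropenyl dienone 3β-alcohol | C=C(C)C1=C[C@@]2(C)[C@H](CC[C@H](O)[C@@H]2C)[C@@H](O[Si](C)(C)C(C)(C)C)C1=O | intermediate
23 | angelic acid, (Z)-2-methylbut-2-enoic acid | C/C=C(/C)C(=O)O | starting material
24 | 3α-angelate 9β-silyl ether dienone | C=C(C)C1=C[C@@]2(C)[C@H](CC[C@@H](OC(=O)/C(C)=C\C)[C@@H]2C)[C@@H](O[Si](C)(C)C(C)(C)C)C1=O | intermediate
25 | 3α-angelate 9β-alcohol dienone | C=C(C)C1=C[C@@]2(C)[C@H](CC[C@@H](OC(=O)/C(C)=C\C)[C@@H]2C)[C@@H](O)C1=O | intermediate
26 | 3-methylbut-2-enoic acid (senecioic acid) | CC(C)=CC(=O)O | starting material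
27 | 3α-angelate 9β-senecioate dienone | C=C(C)C1=C[C@@]2(C)[C@H](CC[C@@H](OC(=O)/C(C)=C\C)[C@@H]2C)[C@@H](OC(=O)C=C(C)C)C1=O | intermediate
28 | CNP0375730.2, 3α-angeloyloxy-9β-senecioyloxy-10βH-eremophil-11-en-8-one | C=C(C)[C@H]1C[C@@]2(C)[C@H](CC[C@@H](OC(=O)/C(C)=C\C)[C@@H]2C)[C@@H](OC(=O)C=C(C)C)C1=O | target

Total step count: 17
Longest linear sequence: 17 steps (1 to 28)

Steps most likely to fail

Step 10 (anodic coupling). The diene radical cation may lose a proton from C10 or C9 and aromatise ring B before C4 arrives, or the enol ethers may be solvolysed at the acidifying anode surface. The fallback sets out from 17 and returns to 18. The same bond is made in homogeneous solution with (NH4)2Ce(NO3)6 (2.2 equiv) and NaHCO3 in MeCN at −40 °C. This is the established cross-coupling of a silyl enol ether with the terminus of a 1-silyloxy-1,3-diene: tetravalent cerium turns the simple enol ether into the α-keto radical at C4, which adds to C5, and a second equivalent oxidises the silyloxyallyl radical to the enone. The reactive intermediate is therefore generated on the other partner and away from an electrode, and the fallback makes no new compound (F0).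

Step 14 (Mitsunobu inversion at C3). Activation of the crowded carbinol may be slow, and elimination toward C4 or esterification with retention may take over. The fallback sets out from 22 and returns to 24. Activation and substitution are separated: Tf2O and pyridine in CH2Cl2 at −20 °C give the 3β-triflate F1, which is displaced at 20 °C in toluene by cesium (Z)-2-methylbut-2-enoate (from 23 and Cs2CO3) with 18-crown-6. The unsolvated carboxylate should substitute with inversion at low temperature.

Step 9 (γ-enolisation). The base may instead remove H-9, which would give the cross-conjugated enol ether and scramble C9, or it may attack the triethylsilyl enol ether. The fallback sets out from 15 and returns to 18. Conjugate addition of PhSeSiMe3 (cat. Me3SiOTf, CH2Cl2, −78 °C) gives the β-phenylselanyl trimethylsilyl enol ether F2, in which the enol ether is fixed at C8=C7. Oxidation at selenium (mCPBA, 1.0 equiv, −78 °C, iPr2NH) and warming triggers selenoxide syn-elimination, which can only take H-5 because C7 is already sp2. The resulting trimethylsilyl dienol ether F3 is electrolysed under the conditions of step 10.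

Further compounds
F0 | step 10 | none | none
F1 | step 14 | 3β-trifluoromethanesulfonate of 22 | C=C(C)C1=C[C@@]2(C)[C@H](CC[C@H](OS(=O)(=O)C(F)(F)F)[C@@H]2C)[C@@H](O[Si](C)(C)C(C)(C)C)C1=O
F2 | step 9 | β-phenylselanyl trimethylsilyl enol ether from 15 (selenium on C6, enol ether C8=C7) | C[C@@H]1C([Se]c2ccccc2)C=C(O[Si](C)(C)C)[C@H](O[Si](C)(C)C(C)(C)C)[C@H]1CC/C(O[Si](CC)(CC)CC)=C/C
F3 | step 9 | trimethylsilyl dienol ether analogue of 17 | CC1=CC=C(O[Si](C)(C)C)[C@H](O[Si](C)(C)C(C)(C)C)[C@H]1CC/C(O[Si](CC)(CC)CC)=C/C
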